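(Readings and results stem from a simulated flask for an exercise; the scatter is artificial.)

3 questions are asked here, and for each I reckon how much X has gone into chains and how many chains share it.

| setting | gamma | epsilon | south-east | south-west |
|---|---|---|---|---|
| X | 0.20 M | 0.84 M | 1.0 M | 0.30 M |
| Q | 9.1 mol% | 9.1 mol% | 9.1 mol% | 9.1 mol% |
| remark | run made earlier | run made earlier |  |  |
| time |  |  | 2.0 h | 2.0 h |

| run | time / min | G / % | X / % |
|---|---|---|---|
| gamma | 5.00 | 13.1 | 87.0 |
| gamma | 12.0 | 18.9 | 81.1 |
| gamma | 25.0 | 26.1 | 73.5 |
| gamma | 40.0 | 32.5 | 67.5 |
| gamma | 50.0 | 35.0 | 65.0 |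
| gamma | 60.0 | 37.3 | 63.2 |
| gamma | 80.0 | 40.3 | 60.1 |
| epsilon | 6.00 | 47.8 | 51.8 |
| epsilon | 10.0 | 64.0 | 36.8 |
| epsilon | 15.0 | 74.2 | 26.0 |
| epsilon | 25.0 | 83.0 | 17.2 |
| epsilon | 40.0 | 86.2 | 13.5 |
| epsilon | 60.0 | 86.2 | 13.4 |
| epsilon | 80.0 | 86.1 | 13.7 |

(readings scatter by 0.3 percentage points)

- which of the two ends with the longer chains by the average number of monomer units in a chain (chains begun, living or dead) ("neither" if they lie within 10%) (south-east / south-west / neither)
- average number of monomer units in a chain (chains begun, living or dead) at the end, south-east
- average number of monomer units in a chain (chains begun, living or dead) at the end, south-west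

- the average divides the monomer in chains by the number of chains begun, living and dead together
- steps that have been proposed: X + Q -> E + G; X + E -> G + E; G + E -> X + E
- the earlier runs do not show the number of chains; that part of a forecast is a guess

I reckon in logarithms, one step on the last. First, the stopping point: in the epsilon run X lies flat from 40.0 min, averaging 13.5% of its charge. That is a floor F of 0.114 M, the equilibrium monomer concentration in the usual term.

Second, the gap X − F falls in a pseudo-first-order way. Its rate in the epsilon run between 6.00 min and 15.0 min, divided by Q0, the charged concentration of Q, gives the closing constant κ, 0.0272 L mol⁻¹ s⁻¹. The powers of ten closed by time t are then D = κ·Q0·t/2.3. At 2.0 h, D is 7.74 for south-east and 2.32 for south-west, so I put both at F.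

Third, with one chain per Q, the length is (X0 − F)/Q0, where X0 is the charged X. That gives 9.74 for south-east and 6.82 for south-west, and I commit to south-east.

The weak link is one chain per Q, since the readings count no chains. In the gamma run, where F is 56.8% of the charge, I run the gap back from 5.00 min and 40.0 min to zero time. This shows a quick jump of 8.17% of the X charged, against a loading of 9.1 mol%. As a reading, that is close enough to keep the link.

The forecast says south-east, with 9.7 and 6.9, on the ground that “there is a fixed equilibrium monomer level”; my south-west length is lower than its figure.

The flask gives south-east, with 9.74 and 6.80.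

    X + Q → E + G (k = 0.105 L mol⁻¹ s⁻¹)
    X + E → G + E, rate k2*[E]*[X] (k = 0.0266 L mol⁻¹ s⁻¹)
    G + E → X + E, rate k3*[E] as long as [G] is above zero (k = 0.00302 s⁻¹)

With κ kept, south-west at 1.00 h reckons to X at 41.6%, and the flask holds 41.8%. Left until 20.0 h, south-west has a length of 6.83. The neighbouring flask is south-west charged with 3.6 mol% of Q, so Q0 is 0.01080 M and D at 2.0 h is 0.920. That leaves 12.1% of the gap standing after the jump. X then reckons to 45.0% of its charge and the length to 15.3; the neighbouring flask gives X 45.3% and a length of 15.2.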